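A small charge of solid substrate, 1.5 M in north, stands beside four flasks of 2.5 M, each at its own temperature, and one earlier run, delta, gives the readings.

| setting | delta | south | north | north-east | north-west | south-east |
|---|---|---|---|---|---|---|
| solid substrate | 2.8 M | 2.5 M | 1.5 M | 2.5 M | 2.5 M | 2.5 M |
| temperature | 35 °C | 75 °C | 50 °C | 15 °C | 35 °C | 65 °C |
| remark | run made earlier |  |  |  |  |  |
| time |  | 1.0 h | 1.0 h | 1.0 h | 1.0 h | 1.0 h |

delta run (percent of the solid substrate charged)

| time / min | target / % | isomer of the product / % | solid substrate / % |
|---|---|---|---|
| 6.00 | 59.2 | 17.8 | 0.4 |
| 12.0 | 54.7 | 28.1 | 1.2 |
| 20.0 | 47.2 | 35.4 | 0 |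
| 25.0 | 46.1 | 36.1 | 0 |
| 30.0 | 45.5 | 37.0 | 0 |
| 40.0 | 42.0 | 38.3 | 0 |

(standard deviation of a reading: 1 percentage point)

- the flasks put in order of share of target in all that became target or isomer of the product, best first, at 1.0 h (south / north / north-east / north-west / south-east)
- the same order at 8.0 h (south / north / north-east / north-west / south-east)
- the share of target in all that became target or isomer of the product of the flask you put first, at 1.0 h
- the share of target in all that became target or isomer of the product of the flask you put last, at 1.0 h

- as a solid, counted per litre of solution: solid substrate
- at the start none of the solid substrate is in solution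
- what has only dissolved of solid substrate counts as not reacted
- the earlier runs do not show what temperature does; that part of a forecast is a guess

Delta shows how the split between the two products moves. Let s = c(target)/(c(target) + c(isomer)) be the share, and let x be its excess over the last share read, which serves as the plateau:

- 6.00 min: s = 76.9 %, x = 25 percentage points
- 12.0 min: s = 66.1 %, x = 14 points
- 20.0 min: s = 57.1 %, x = 4.8 points
- 40.0 min: s = 52.3 %, the plateau as read

If the excess shrinks in proportion to itself, dx/dt = −x/τ integrates to x = x(start)·exp(−t/τ). Here τ is the share's relaxation time, the time in which the excess falls by a factor e. The first two rows give 10.3 min. The next two give 7.66 min, which is not far off, given a scatter of 1 point in each reading. The first and third rows together give 8.61 min.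

North-west has delta's temperature, so, taking its slightly smaller charge to change nothing, its hour holds 6.97 relaxation times. That leaves 0.0941 % of any excess, so the reckoning here commits north-west to about 52.3 %. Temperature is beyond these runs, so the other flasks stay guesses.

The forecast gives north-east > south > south-east > north > north-west at 1.0 h and south > south-east > north > north-west > north-east at 8.0 h, with 74 % first and 50 % last, where the reckoning here holds 52.3 %. Of the flasks it takes as equilibrated it says: “The ordering among the equilibrated flasks is a guess”.

South comes first with 91.7 %, above the 74 % that the forecast gave north-east, its first flask. The order is south > south-east > north-east > north > north-west at 1.0 h and south > south-east > north > north-west > north-east at 8.0 h.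

starting material ⇌ target (K = 2.70, k = 1.13 /min, Ea = 84.0 kJ/mol, ΔH = −17.0 kJ/mol); starting material ⇌ isomer of the product (K = 2.40, k = 0.160 /min, Ea = 94.0 kJ/mol, ΔH = −68.0 kJ/mol); solid substrate ⇌ starting material, rate k3*(cs3 - [starting material]) while solid is left; crystals form when [starting material] > cs3 (solubility = 1.20 M, k = 0.978 /min); (constants at 35 °C) North-west stands last at 1.0 h with 53.0 %, reads 52.9 % at 8.0 h, and ten times the time makes no difference there; by the reckoning its hour held 6.97 relaxation times. North-east's share falls from 79.8 % at 1.0 h to 37.3 % at 8.0 h. Its share at 10.0 h, 32.6 %, is still falling and stands in roughly for a plateau; with it the same closed form gives north-east a τ near 3.03 h, far longer than delta's 8.61 min. North-east at 1.0 h, under kinetic rather than thermodynamic control, has about 0.330 of one relaxation time behind it.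

The readings were computed with constants of no real substance, noise included.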